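All runs come from a simulation for an exercise, noise included.

- elm: solid substrate 0.10 M; coupling partner 0.20 M; run made earlier
- flask: solid substrate 0.20 M; coupling partner 0.200 M; time 4.0 d
elm run (percent of the solid substrate charged)

| time / h | target / % | starting material / % |
|---|---|---|
| 1.50 | 0 | 5.8 |
| 4.00 | 3.6 | 13.5 |
| 8.00 | 9.8 | 18.0 |
| 20.0 | 30.0 | 24.2 |

(each reading ± 1 percentage point)
- in percentages every species weighs as the solid substrate in it: one side product B counts as two
- as a solid, counted per litre of solution: solid substrate
- the earlier runs were read with a standard deviation of 1 percentage point
- on the list of suspects stand: solid substrate <-> starting material; target <-> isomer of the product; starting material + coupling partner -> target; starting material -> side product A; 2 starting material -> side product B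
- at the start none of the solid substrate is in solution
- starting material means what is dissolved; the solid is not counted in it
- amount of target at 4.0 d, in percent of the solid substrate charged
- concentration of starting material in solution at 25 h, in percent of saturation
- the change that raises the amount of target at 4.0 d, in percent of the solid substrate charged most ("none" if none brings more than 2 percentage points) (gamma / zeta / alpha / none)
- amount of target at 4.0 d, in percent of the solid substrate charged, after zeta
- gamma: doubling the solubility of the solid substrate, all else as stated
- zeta: doubling the amount of coupling partner, all else as stated
- alpha: doubling the dissolution coefficient of the solid substrate, all else as stated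

1. If solid substrate enters solution at a rate r set by the solution and not by the solid charge, two flasks with equal coupling partner run alike while solid lies in both. The elm run (0.10 M solid substrate) and this flask (0.20 M) form such a pair, both at 0.200 M coupling partner.

2. In the elm run, target plus starting material gain 2.20 mM h⁻¹ between 8.00 h and 20.0 h. This is a reading, and a low one for r, since isomer of the product, side product A and side product B go unread. It is slower than the 3.87 mM h⁻¹ of the first interval.

3. This flask needs 90.9 h at that rate. Charge over r is the dissolution time τ. For the elm run, τ is 45.5 h.

4. The elm run's last reading, 30.0% target, stands before its τ. At that hour this flask should hold the same concentration, which reads 15.0% of its larger charge. Its window of 4.0 d is longer than τ, so this reckoning expects the solid dissolved by then, little gain from faster dissolution or higher solubility, and the gain from more coupling partner.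

5. The forecast gives 70%, 54%, zeta and 96%, holding that “solid persists to 96 h”; on the solid, the reckoning here differs.

6. The flask gives 50.8%, 38.7%, zeta and 62.4%.

    solid substrate ⇌ starting material, rate k1*(cs1 - [starting material]) while solid is left; crystals form when [starting material] > cs1 (solubility = 0.0670 M, k = 0.0750 h⁻¹)
    target ⇌ isomer of the product (K = 0.470, k = 0.290 h⁻¹)
    starting material + coupling partner → target (k = 0.620 M⁻¹ h⁻¹)
    starting material → side product A (k = 0.0120 h⁻¹)
    2 starting material → side product B (k = 0.150 M⁻¹ h⁻¹)

7. At 4.0 d this flask holds 0% solid substrate, and doubling the dissolution coefficient moves target by −0.023 percentage points. The pseudo-first-order half-life of starting material towards target, 0.92 d, is shorter than the 2.4 d towards side product A, and target stands at 50.8% beside 23.8% isomer of the product.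

8. With 0.34 M solid substrate, τ becomes 155 h, longer than the window, so solid should remain. That flask holds 21.2% solid substrate and 33.3% target at 4.00 d.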